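## Structural features

The target is a monocyclic, iridal-type triterpenoid ester built on one cyclohexane ring. Ring numbering: C1 is the CH carrying the 3-(stearoyloxy)propyl arm, C2 the ring end of an exocyclic tetrasubstituted enal C2=C(CH3)CHO, C3 and C4 are CH2, C5 is a tertiary carbinol with a methyl group, and C6 is a quaternary carbon with a methyl group and a thirteen-carbon trienyl chain. The chain holds an allylic secondary alcohol (R) between two E-trisubstituted alkenes and ends in a prenyl unit. C1, C6 and C5 are contiguous stereocentres (1S,5S,6R): the two methyl groups and the arm lie on one face, the C5 hydroxyl and the chain on the other. The fourth stereocentre is five bonds from the ring and cannot be controlled from it. Fragile groups are the enal (formyl group cis to the crowded C1, gamma-hydrogen at C1 open to dienolisation), the allylic alcohol (ionisation), the skipped polyene (acid, electrophiles) and the single primary ester beside free secondary and tertiary hydroxyls. The real difficulty is the pair of vicinal fully substituted carbons C5/C6, then the geometry of the tetrasubstituted enal and the epimerisable C1. The key step uses the fact that C6 with its methyl and 4-methylpent-3-enyl branch is C3 of a geranyl unit, while C5 with its methyl and the C4–C3–C2 tether is the ketone end of a levulinate. A gamma-selective allylboration therefore makes the C5–C6 bond, fixes both centres, and leaves a vinyl group (future C1 and first arm carbon) and an acyl carbon (future C2).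

## Logic of the disconnections

30 to 27 and 28: the acyl–oxygen bond of the ester is cut. The ester is the group most sensitive to bases and nucleophiles and its eighteen carbons add nothing to the problem, so it comes last. This removes a third of the carbon atoms. The forward step must acylate one primary hydroxyl beside a secondary allylic and a tertiary one without disturbing the enal (step 17); 27 is uncovered from 26 by loss of three silyl groups (step 16).

26 to 24, 23 and 20: the formyl C=O is traced to a C–S bond (24), the exocyclic C–CH3 bond is cut (23), and the C2=C bond is traced to a C2 ketone plus a two-carbon acetylide (20). The reason is that the formyl group must sit on the more crowded side of a tetrasubstituted alkene, which olefination or sigmatropic transposition of a ketone does not secure. In 23 the exocyclic carbons lie on a line, so no geometry exists until the methyl group enters, and it must enter in the ring plane. The gain is that the only stereogenic alkene of the ring becomes a ketone. The demand is methyl delivery to the central allene carbon from the C3 side (step 14) and carbanion chemistry that does not let the alkene rotate (step 15).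

20 to 19, 17 and 15: the bond between the first and second arm carbons is cut, giving the exocyclic enone 15 and a vinyl donor; the primary C–O bond of 19 comes from the terminal alkene of 17, and 20 is the doubly silylated form. The cut is placed there because 15 is the direct ring-opening product of a cyclopropanol and its beta-carbon is the carbon that needs extending. The arm shrinks to one carbon. The demands are a clean conjugate addition, control of C1 on protonation (step 10), and hydroboration of the one monosubstituted alkene beside a ketone (step 11).

15 to 14 and 13: the C1–C2 bond and the C2–CH2 bond are cut, which opens the carbocycle. 13 already holds C2 at the acyl level and C1 as an alkene carbon, so nothing has to be added to close the ring. The gain is an acyclic chain on a five-membered lactone. The forward steps demand that low-valent titanium pick the monosubstituted alkene among four alkenes and close a six-membered ring onto a lactone (step 8), and that ring opening cleave the external cyclopropane bond (step 9).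

13 to 12, 11, 10, and then 7 and 8: the bond between the carbinol carbon and its CH2 neighbour is cut, giving 7 and 8; the carbinol configuration is traced through ketone 11. The cut falls between the two isoprenoid halves at the only heteroatom of the chain, and 8 brings ten carbons with both alkenes in place. The demands are alpha-selective allyl transfer with retention of the E geometry, to an aldehyde in the presence of a lactone (step 4), and a catalyst-controlled ketone reduction (step 6), because the ring cannot influence this centre.

7 to 5: one allylic C–H bond of the E-methyl group becomes C=O. The prenyl terminus is the only electron-rich alkene with allylic hydrogens, since the vinyl group sits on a quaternary carbon. The demand is E-selective allylic oxidation (step 3).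

5 to 2 and 3: the C5–C6 bond is cut, and the lactone C–O bond is traced to an ester. This single cut removes both fully substituted stereocentres and returns two achiral materials. The demand is gamma-selectivity, a chair with the ketone methyl axial, and catalyst control of the ketone face (step 2).

2 to 1: the C–B bond is traced to the C–O bond of the allylic alcohol, with retention of the E alkene (step 1).

## Other disconnections considered

Alternative 1: The cut runs through C1–C6 and C4–C5. The diene A1 and the chiral butenolide A2 would undergo a [4+2] cycloaddition under high pressure to give the cis-fused lactone acetal A3.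
- In its favour: both fully substituted ring carbons form together and their cis relationship follows from suprafacial addition to a cyclic dienophile. The menthyloxy acetal shields one face and so sets the absolute configuration. The silyloxy group steers the regiochemistry and leaves C2 as a regiodefined enol ether. C1 is set in the same event.
- Against it here: a tetrasubstituted dienophile is a poor partner, hence the pressure. The endo/exo preference that decides C1 is not secured. A3 carries a carboxyl carbon on C5 where the target has oxygen, so a carbon-to-oxygen degradation is needed. The acetal carbon on C6 is only the first of thirteen chain carbons.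
- Comparison: on structure the cycloaddition is the better of the two for C1, which the chosen plan sets later by protonation. It is the equal of the chosen plan in arriving at a C2 ketone from which the enal must still be built. On mechanism, an auxiliary-controlled pericyclic step stands against a catalytic allyl transfer that needs no stoichiometric chiral material. On step economy the chosen plan is ahead, because O5 and ten chain carbons are in place directly after its key step.

Alternative 2: The cut is the C1–C2 bond of the 1,7-enyne A4. Zirconium-mediated bicyclisation would join the vinyl group on C6 to the but-2-ynyl alkyne, and iodinolysis of the metallacycle would give the diiodide A5.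
- In its favour: syn-carbometalation fixes the enal geometry, since the carbon that becomes the formyl group is tied to C1 through the metallacycle. The alkenyl and the primary alkyl iodide are distinct handles for the formyl group and the arm. C1 is set in the ring closure.
- Against it here: the metal is used in stoichiometric amount. The facial selectivity at C1 next to the quaternary C6 is not assured. The two iodides must be differentiated, by a two-carbon extension with a terminal oxygen at one and a formylation at the other. A4 still needs the C5/C6 pair, for which a lactone of the kind made in the chosen key step would first have to be homologated to the alkyne.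
- Comparison: on structure this alternative is the better one for the enal geometry, which the chosen plan takes from steric approach control on an allene. For the vicinal stereocentres it offers nothing of its own. On mechanism both ring closures add a low-valent early transition metal to the same vinyl group; the titanium version delivers C2 already oxidised. On step economy the two are close: what is saved in the enal sequence is spent on making the alkyne and on telling the two iodides apart.

Alternative 3: The cuts are the bond from C6 to the first chain carbon and the bond from C1 to the arm. The bromoacetal A6 of a quinol-derived enone would give a radical that closes 5-exo onto C6, and the alpha-keto radical at C1 would be trapped by the allylstannane A7 to give the bicyclic ketone A8.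
- In its favour: two C–C bonds and two stereocentres arise in one chain process. The cis ring fusion relays C5 to C6, and the allyl group enters trans to the new ring, which is the required configuration at C1. The allyl group is the complete three-carbon arm, one hydroboration from the alcohol.
- Against it here: the absolute configuration rests on an enantioenriched tertiary alcohol in A6 that must itself be made or resolved. Organotin reagents are used in stoichiometric amount. The acetal stub supplies two chain carbons only, and the rest of the chain with its remote carbinol must follow.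
- Comparison: on structure the alternative is better at C1 and the arm, because the chosen plan needs three steps from the cyclopropanol to reach the same 2-allyl ketone stage. It is equal in ending at a C2 ketone. On mechanism a substrate-controlled radical cascade stands against a closed, catalyst-controlled transition state, and only the latter creates absolute configuration. On step economy the chosen plan is ahead on the chain and behind on the arm.

Key step: step 2

Remark on the structures: the configurations of 2, 3 and 5 were checked against the target and against the chair model (E-geranyl, ketone methyl axial). They agree (5S,6R in ring numbering), so no structure is corrected. 2 is used as the free boronic acid so that exchange with the diol is fast, and 3 keeps its ester so that lactonisation traps the tertiary alkoxide.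

Assumption: (R)-3,3'-dibromo-BINOL is taken to deliver the allyl group to the Re face of 3. This sense is assigned by analogy with aryl methyl ketones and should be confirmed on 5; the (S)-diol gives the mirror-image series with no other change.

Assumption: 8 is bought. The cyclopropane face drawn for 14 is the one expected from the bridged titanacycle; either face serves because C1 and C2 become trigonal in step 9.

## Steps

Step 1
Reactants: 1 geraniol
Product: 2 (E)-geranylboronic acid
Conditions: B2(OH)4, Pd(MeCN)4(BF4)2 (cat.), DMSO/MeOH, rt, argon
Reagents that add atoms: tetrahydroxydiboron, OB(O)B(O)O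
Why: Palladium-catalysed borylation of the free allylic alcohol; the allylpalladium intermediate is borylated at the less hindered terminus with retention of the E geometry, so the linear allylboronic acid should form. It is kept under argon and used at once, since oxidation and boroxine formation are the loss channels.

Step 2
Reactants: 2 (E)-geranylboronic acid; 3 ethyl levulinate
Product: 5 (5S)-5-[(3R)-3,7-dimethylocta-1,6-dien-3-yl]-5-methyloxolan-2-one, via hydroxy ester 4 (not isolated)
Conditions: (R)-3,3'-Br2-BINOL (20 mol %), t-BuOH, 3 Å MS, toluene, 0 °C to rt; then p-TsOH (cat.), CH2Cl2, rt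
Reagents that add atoms: none
Why: Exchange of the boronic acid hydroxyls with the chiral diol gives a more Lewis acidic cyclic boronate, which binds the ketone oxygen and transfers the allyl group through a closed six-membered chair with allylic transposition; the closest known reaction type is the diol-catalysed allylboration of ketones with gamma,gamma-disubstituted allylboronic acids. The new bond joins the former ketone carbon (C5) to the geranyl gamma-carbon (C6), which thereby carries methyl, 4-methylpent-3-enyl and vinyl. Relative configuration is controlled by the chair: the E alkene places the chain equatorial and the C6 methyl axial, and the ketone places its methyl axial and the ester-bearing arm equatorial, which gives the 5S,6R pair with the two methyl groups cis in the later ring. Absolute configuration is controlled by the diol on boron, which leaves the Re face of the ketone open; t-BuOH holds back the uncatalysed boroxine pathway. The tertiary borate then attacks the ethyl ester (5-exo-trig acyl substitution) and closes the gamma-lactone, which is not a ring of the target but protects O5 and keeps C2 at the acyl level. The step needs gamma- over alpha-attack (secured by the cyclic transition state), discrimination of methyl from the CH2CH2CO2Et arm (secured by their size difference), and ketone over ester selectivity (allylboronic acids do not add to esters).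

Step 3
Reactants: 5 (5S)-5-[(3R)-3,7-dimethylocta-1,6-dien-3-yl]-5-methyloxolan-2-one
Product: 7 (2E,6R)-2,6-dimethyl-6-[(2S)-2-methyl-5-oxooxolan-2-yl]octa-2,7-dienal, via allylic alcohol 6 (not isolated)
Conditions: SeO2 (cat.), t-BuOOH, salicylic acid (cat.), CH2Cl2, rt; then MnO2, CH2Cl2, rt
Reagents that add atoms: tert-butyl hydroperoxide, CC(C)(C)OO (terminal oxidant; the oxygen is relayed by SeO2, O=[Se]=O)
Why: Selenium dioxide allylic oxidation (ene reaction, then [2,3]-shift) is selective for the E-methyl group of the trisubstituted alkene; the vinyl group has no allylic hydrogen and the lactone is inert. MnO2 converts any allylic alcohol left into the same E enal.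

Step 4
Reactants: 7 (2E,6R)-2,6-dimethyl-6-[(2S)-2-methyl-5-oxooxolan-2-yl]octa-2,7-dienal; 8 geranyl chloride
Product: 10 lactone carbinol (both C8 epimers), via geranylbarium chloride 9 (not isolated)
Conditions: BaI2, LiC12H10 (lithium biphenylide), THF, rt; 8, −78 °C; then 7, −78 °C
Reagents that add atoms: none
Why: Allylbarium reagents add to aldehydes 1,2 at the alpha-carbon with retention of the allyl E geometry (Barbier–Grignard-type addition), and at −78 °C the aldehyde should react well before the lactone. The new carbinol forms as both epimers, which steps 5 and 6 correct.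

Step 5
Reactants: 10 lactone carbinol (both C8 epimers)
Product: 11 lactone enone
Conditions: Dess–Martin periodinane (DMP), NaHCO3, CH2Cl2, 0 °C
Reagents that add atoms: none
Why: Buffered Dess–Martin oxidation of the secondary allylic alcohol removes the uncontrolled stereocentre; neutral, cold conditions should keep the beta,gamma-alkene from moving into conjugation.

Step 6
Reactants: 11 lactone enone
Product: 12 (8R)-lactone carbinol
Conditions: (S)-2-methyl-CBS-oxazaborolidine (cat.), catecholborane, toluene, −78 °C
Reagents that add atoms: none
Why: CBS reduction under reagent control: the alpha-methyl alkenyl group acts as the large substituent and the CH2-allyl group as the small one, so the (S)-catalyst should give the 8R alcohol, as with aryl methyl ketones. Catecholborane leaves the lactone and the alkenes untouched at this temperature.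

Step 7
Reactants: 12 (8R)-lactone carbinol
Product: 13 silyl ether lactone
Conditions: TBSCl, imidazole, DMF, rt
Reagents that add atoms: tert-butyldimethylsilyl chloride, CC(C)(C)[Si](C)(C)Cl
Why: Standard silylation of the only free hydroxyl; the ether shields the allylic alcohol from the organometallic, oxidative and sulfinylating steps that follow.

Step 8
Reactants: 13 silyl ether lactone
Product: 14 cyclopropanol diol
Conditions: Ti(OiPr)4, c-C5H9MgCl (slow addition), THF, rt
Reagents that add atoms: none
Why: Intramolecular Kulinkovich cyclopropanation: the titanacyclopropane (formally divalent titanium) exchanges with the only monosubstituted alkene, its internal carbon attacks the lactone carbonyl (C1–C2 bond, six-membered ring), the ring oxygen is expelled as the C5 alkoxide and the second C–Ti bond closes the cyclopropanol. Trisubstituted alkenes and the silyl ether take no part.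

Step 9
Reactants: 14 cyclopropanol diol
Product: 15 2-methylene ketone
Conditions: Pd(OAc)2 (cat.), pyridine, O2 (1 atm), toluene, 80 °C
Reagents that add atoms: none
Why: Known aerobic ring opening of cyclopropanols to enones: the palladium alkoxide undergoes beta-carbon elimination at the less substituted bond (C2–CH2), and beta-hydride elimination from the primary alkylpalladium gives the exocyclic enone. The alkene cannot move into the ring because C1 lies between the carbonyl and the quaternary C6; the crude enone is used at once.

Step 10
Reactants: 15 2-methylene ketone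
Product: 17 2-allyl ketone, via bis(trimethylsilyl) enol ether 16 (not isolated)
Conditions: CH2=CHMgBr, CuBr·SMe2 (cat.), Me3SiCl, THF, −78 °C; then aq. HCl, THF, 0 °C
Reagents that add atoms: vinylmagnesium bromide, C=C[Mg]Br
Why: Copper-catalysed conjugate addition of the vinyl Grignard reagent, accelerated by the silyl chloride, adds the two missing arm carbons; dilute acid then frees the ketone and the C5 hydroxyl. C1 is set on protonation: the half-chair with the C6 methyl pseudo-axial (chain and C5 methyl equatorial) should be protonated anti to that methyl, and this is also the more stable, arm-equatorial epimer, so later base contact (step 11) should converge on it.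

Step 11
Reactants: 17 2-allyl ketone
Product: 19 hydroxypropyl ketone, via pinacol boronate 18 (not isolated)
Conditions: HBpin, RhCl(PPh3)3 (cat.), THF, rt; then H2O2, aq. NaOH, 0 °C
Reagents that add atoms: hydrogen peroxide, OO
Why: Rhodium-catalysed hydroboration is selective for the monosubstituted terminal alkene over the trisubstituted ones and, being catalysed, should outrun ketone reduction; alkaline peroxide oxidation with retention gives the anti-Markovnikov primary alcohol. The basic medium also equilibrates C1 toward the equatorial arm.

Step 12
Reactants: 19 hydroxypropyl ketone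
Product: 20 bis(triethylsilyl) ketone
Conditions: Et3SiOTf, 2,6-lutidine, CH2Cl2, −78 to 0 °C
Reagents that add atoms: triethylsilyl triflate, CC[Si](CC)(CC)OS(=O)(=O)C(F)(F)F
Why: The silyl triflate silylates the primary and the hindered tertiary hydroxyl at low temperature, where 2,6-lutidine does not enolise the ketone. The tertiary ether is needed so that only the alkoxide made in step 13 is sulfinylated.

Step 13
Reactants: 20 bis(triethylsilyl) ketone
Product: 23 allenyl sulfone, via magnesium alkoxide 21 (not isolated), via propargylic sulfinate 22 (not isolated)
Conditions: HC≡CMgBr, CeCl3, THF, −78 to 0 °C; then p-TolS(O)Cl, −78 °C to rt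
Reagents that add atoms: ethynylmagnesium bromide, C#C[Mg]Br; 4-methylbenzenesulfinyl chloride, Cc1ccc(cc1)S(Cl)=O
Why: The cerium-modified acetylide adds to the hindered, enolisable ketone (equatorial attack, trans to the axial C6 methyl; the C2 configuration is lost again). The alkoxide is trapped as a tertiary propargylic sulfinate, which undergoes the known [2,3]-sigmatropic sulfinate-to-sulfone shift to the allene on warming.

Step 14
Reactants: 23 allenyl sulfone
Product: 24 (Z)-allyl sulfone
Conditions: Me2CuLi (from CuI and MeLi), Et2O/THF, −78 °C; aq. NH4Cl
Reagents that add atoms: lithium dimethylcuprate, [Li+].C[Cu-]C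
Why: Cuprate conjugate addition to an allenyl sulfone occurs at the central allene carbon, within the plane of C1–C2–C3; the equatorial arm on C1 blocks that side, so methyl should enter syn to C3 and leave the sulfonylmethyl carbon syn to C1. The alpha-sulfonyl carbanion does not rotate about the C2=C bond and is protonated at the alpha-carbon to give the allyl sulfone.

Step 15
Reactants: 24 (Z)-allyl sulfone
Product: 26 silylated (Z)-enal, via lithiated sulfone 25 (not isolated)
Conditions: n-BuLi, THF, −78 °C; then (Me3SiO)2, −78 to 0 °C
Reagents that add atoms: bis(trimethylsilyl) peroxide, C[Si](C)(C)OO[Si](C)(C)C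
Why: Oxidative desulfonylation: the alpha-sulfonyl allyl anion is oxygenated at the alpha-carbon by the silyl peroxide and the alpha-silyloxy sulfone collapses to the aldehyde with loss of sulfinate. Allylic sulfonyl anions keep their alkene geometry at low temperature, so the Z enal should result, and C1 is not touched because no base is left.

Step 16
Reactants: 26 silylated (Z)-enal
Product: 27 triol
Conditions: HF·pyridine, pyridine, THF, 0 °C to rt
Reagents that add atoms: none
Why: Fluoride-mediated cleavage of all three silyl ethers under buffered conditions that should spare the enal, the allylic alcohol and the C1 stereocentre.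

Step 17
Reactants: 27 triol; 28 stearic acid
Product: 30 target stearate, via stearoyl chloride 29 (not isolated)
Conditions: 28, (COCl)2, DMF (cat.), CH2Cl2, rt; then 27, 2,4,6-collidine, CH2Cl2, −78 °C
Reagents that add atoms: none
Why: Acylation with an acid chloride and the hindered base collidine at low temperature discriminates sterically in favour of the primary hydroxyl over the secondary allylic and tertiary ones. No base strong enough to dienolise the enal is present.

## Compound list

In the names, "TBSO-trienyl" is (3E,5R,7E)-5-(tert-butyldimethylsilyloxy)-4,8,12-trimethyltrideca-3,7,11-trien-1-yl; "ring locants" are C1–C6 as defined under Structural features.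

1 | geraniol, (2E)-3,7-dimethylocta-2,6-dien-1-ol | CC(C)=CCC/C(C)=C/CO | starting material
2 | (E)-geranylboronic acid, [(2E)-3,7-dimethylocta-2,6-dien-1-yl]boronic acid | CC(C)=CCC/C(C)=C/CB(O)O | intermediate
3 | ethyl levulinate, ethyl 4-oxopentanoate | CCOC(=O)CCC(C)=O | starting material
4 | ethyl (4S,5R)-5-ethenyl-4-hydroxy-4,5,9-trimethyldec-8-enoate (formed as its borate) | CCOC(=O)CC[C@](C)(O)[C@@](C)(C=C)CCC=C(C)C | intermediate
5 | (5S)-5-[(3R)-3,7-dimethylocta-1,6-dien-3-yl]-5-methyloxolan-2-one | O=C1CC[C@](C)(O1)[C@@](C)(C=C)CCC=C(C)C | intermediate
6 | (5S)-5-[(3R,6E)-8-hydroxy-3,7-dimethylocta-1,6-dien-3-yl]-5-methyloxolan-2-one | O=C1CC[C@](C)(O1)[C@@](C)(C=C)CC/C=C(\C)CO | intermediate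
7 | (2E,6R)-2,6-dimethyl-6-[(2S)-2-methyl-5-oxooxolan-2-yl]octa-2,7-dienal | O=C1CC[C@](C)(O1)[C@@](C)(C=C)CC/C=C(\C)C=O | intermediate
8 | geranyl chloride, (2E)-1-chloro-3,7-dimethylocta-2,6-diene | CC(C)=CCC/C(C)=C/CCl | starting material
9 | geranylbarium chloride | CC(C)=CCC/C(C)=C/C[Ba]Cl | intermediate
10 | (5S)-5-[(3R,6E,10E)-8-hydroxy-3,7,11,15-tetramethylhexadeca-1,6,10,14-tetraen-3-yl]-5-methyloxolan-2-one, 8R and 8S epimers | O=C1CC[C@](C)(O1)[C@@](C)(C=C)CC/C=C(\C)C(O)C/C=C(\C)CCC=C(C)C | intermediate
11 | (5S)-5-[(3R,6E,10E)-3,7,11,15-tetramethyl-8-oxohexadeca-1,6,10,14-tetraen-3-yl]-5-methyloxolan-2-one | O=C1CC[C@](C)(O1)[C@@](C)(C=C)CC/C=C(\C)C(=O)C/C=C(\C)CCC=C(C)C | intermediate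
12 | (5S)-5-[(3R,6E,8R,10E)-8-hydroxy-3,7,11,15-tetramethylhexadeca-1,6,10,14-tetraen-3-yl]-5-methyloxolan-2-one | O=C1CC[C@](C)(O1)[C@@](C)(C=C)CC/C=C(\C)[C@H](O)C/C=C(\C)CCC=C(C)C | intermediate
13 | (5S)-5-[(3R,6E,8R,10E)-8-(tert-butyldimethylsilyloxy)-3,7,11,15-tetramethylhexadeca-1,6,10,14-tetraen-3-yl]-5-methyloxolan-2-one | O=C1CC[C@](C)(O1)[C@@](C)(C=C)CC/C=C(\C)[C@H](O[Si](C)(C)C(C)(C)C)C/C=C(\C)CCC=C(C)C | intermediate
14 | cyclopropanol diol: 4,5-dimethyl-5-(TBSO-trienyl)bicyclo[4.1.0]heptane-1,4-diol; ring locants: CH2 bridging C1 and C2, OH on C2 and C5, methyls on C5 and C6 cis, chain cis to the C5 hydroxyl, cyclopropane CH2 on the face of the C5 hydroxyl | O[C@@]12CC[C@](C)(O)[C@](C)(CC/C=C(\C)[C@H](O[Si](C)(C)C(C)(C)C)C/C=C(\C)CCC=C(C)C)[C@@H]1C2 | intermediate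
15 | (3R,4S)-4-hydroxy-3,4-dimethyl-2-methylidene-3-(TBSO-trienyl)cyclohexan-1-one | C=C1C(=O)CC[C@](C)(O)[C@]1(C)CC/C=C(\C)[C@H](O[Si](C)(C)C(C)(C)C)C/C=C(\C)CCC=C(C)C | intermediate
16 | bis(trimethylsilyl) enol ether: ring locants C1=C2 enol ether with OSiMe3 on C2, allyl on C1, OSiMe3 and CH3 on C5 (S), CH3 and TBSO-trienyl on C6 (R) | C=CCC1=C(O[Si](C)(C)C)CC[C@](C)(O[Si](C)(C)C)[C@]1(C)CC/C=C(\C)[C@H](O[Si](C)(C)C(C)(C)C)C/C=C(\C)CCC=C(C)C | intermediate
17 | (2R,3R,4S)-4-hydroxy-3,4-dimethyl-2-(prop-2-en-1-yl)-3-(TBSO-trienyl)cyclohexan-1-one (allyl cis to both methyls) | C=CC[C@H]1C(=O)CC[C@](C)(O)[C@]1(C)CC/C=C(\C)[C@H](O[Si](C)(C)C(C)(C)C)C/C=C(\C)CCC=C(C)C | intermediate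
18 | pinacol boronate: 17 with the allyl group converted to 3-(4,4,5,5-tetramethyl-1,3,2-dioxaborolan-2-yl)propyl | CC1(C)OB(CCC[C@H]2C(=O)CC[C@](C)(O)[C@]2(C)CC/C=C(\C)[C@H](O[Si](C)(C)C(C)(C)C)C/C=C(\C)CCC=C(C)C)OC1(C)C | intermediate
19 | (2R,3R,4S)-4-hydroxy-2-(3-hydroxypropyl)-3,4-dimethyl-3-(TBSO-trienyl)cyclohexan-1-one | OCCC[C@H]1C(=O)CC[C@](C)(O)[C@]1(C)CC/C=C(\C)[C@H](O[Si](C)(C)C(C)(C)C)C/C=C(\C)CCC=C(C)C | intermediate
20 | (2R,3R,4S)-3,4-dimethyl-4-(triethylsilyloxy)-2-[3-(triethylsilyloxy)propyl]-3-(TBSO-trienyl)cyclohexan-1-one | CC[Si](CC)(CC)OCCC[C@H]1C(=O)CC[C@](C)(O[Si](CC)(CC)CC)[C@]1(C)CC/C=C(\C)[C@H](O[Si](C)(C)C(C)(C)C)C/C=C(\C)CCC=C(C)C | intermediate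
21 | bromomagnesium alkoxide of the C2 ethynyl carbinol: 20 with C2 carrying ethynyl (equatorial) and OMgBr (axial, cis to the methyls) | CC[Si](CC)(CC)OCCC[C@H]1[C@](O[Mg]Br)(C#C)CC[C@](C)(O[Si](CC)(CC)CC)[C@]1(C)CC/C=C(\C)[C@H](O[Si](C)(C)C(C)(C)C)C/C=C(\C)CCC=C(C)C | intermediate
22 | propargylic 4-methylbenzenesulfinate of the same carbinol (both configurations at sulfur) | CC[Si](CC)(CC)OCCC[C@H]1[C@](OS(=O)c2ccc(C)cc2)(C#C)CC[C@](C)(O[Si](CC)(CC)CC)[C@]1(C)CC/C=C(\C)[C@H](O[Si](C)(C)C(C)(C)C)C/C=C(\C)CCC=C(C)C | intermediate
23 | allenyl sulfone: ring locants (1S,5S,6R), C2 carrying =C=CH–SO2(4-methylphenyl), both allene axial epimers; C1 3-(triethylsilyloxy)propyl, C5 OSiEt3 and CH3, C6 CH3 and TBSO-trienyl | CC[Si](CC)(CC)OCCC[C@H]1C(=C=CS(=O)(=O)c2ccc(C)cc2)CC[C@](C)(O[Si](CC)(CC)CC)[C@]1(C)CC/C=C(\C)[C@H](O[Si](C)(C)C(C)(C)C)C/C=C(\C)CCC=C(C)C | intermediate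
24 | (Z)-allyl sulfone: as 23 with C2=C(CH3)CH2SO2(4-methylphenyl), sulfonylmethyl cis to C1 | CC[Si](CC)(CC)OCCC[C@H]1/C(=C(/C)CS(=O)(=O)c2ccc(C)cc2)CC[C@](C)(O[Si](CC)(CC)CC)[C@]1(C)CC/C=C(\C)[C@H](O[Si](C)(C)C(C)(C)C)C/C=C(\C)CCC=C(C)C | intermediate
25 | alpha-lithio derivative of 24 | CC[Si](CC)(CC)OCCC[C@H]1/C(=C(/C)C([Li])S(=O)(=O)c2ccc(C)cc2)CC[C@](C)(O[Si](CC)(CC)CC)[C@]1(C)CC/C=C(\C)[C@H](O[Si](C)(C)C(C)(C)C)C/C=C(\C)CCC=C(C)C | intermediate
26 | silylated (Z)-enal: ring locants (1S,5S,6R), C2=C(CH3)CHO with CHO cis to C1; C1 3-(triethylsilyloxy)propyl, C5 OSiEt3 and CH3, C6 CH3 and TBSO-trienyl | CC[Si](CC)(CC)OCCC[C@H]1/C(=C(/C)C=O)CC[C@](C)(O[Si](CC)(CC)CC)[C@]1(C)CC/C=C(\C)[C@H](O[Si](C)(C)C(C)(C)C)C/C=C(\C)CCC=C(C)C | intermediate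
27 | triol: (2Z)-2-[(ring locants 1S,5S,6R)-5-hydroxy-1-(3-hydroxypropyl)-5,6-dimethyl-6-[(3E,5R,7E)-5-hydroxy-4,8,12-trimethyltrideca-3,7,11-trien-1-yl]cyclohex-2-ylidene]propanal | OCCC[C@H]1/C(=C(/C)C=O)CC[C@](C)(O)[C@]1(C)CC/C=C(\C)[C@H](O)C/C=C(\C)CCC=C(C)C | intermediate
28 | stearic acid, octadecanoic acid | CCCCCCCCCCCCCCCCCC(=O)O | starting material
29 | stearoyl chloride, octadecanoyl chloride | CCCCCCCCCCCCCCCCCC(=O)Cl | intermediate
30 | target: 3-[(ring locants 1S,5S,6R)-5-hydroxy-5,6-dimethyl-2-[(2Z)-1-oxopropan-2-ylidene]-6-[(3E,5R,7E)-5-hydroxy-4,8,12-trimethyltrideca-3,7,11-trien-1-yl]cyclohexyl]propyl octadecanoate | CCCCCCCCCCCCCCCCCC(=O)OCCC[C@H]1/C(=C(/C)C=O)CC[C@](C)(O)[C@]1(C)CC/C=C(\C)[C@H](O)C/C=C(\C)CCC=C(C)C | target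

## Step count and least certain steps

Total: 17 steps. Longest linear sequence: 17 steps, from 1 to 30; 3, 8 and 28 enter as purchased materials.

Step 2 (key step). What may go wrong: weak discrimination between the methyl group and the CH2CH2CO2Et arm in the chair (low diastereomeric purity), a competing uncatalysed addition through the boroxine, or the opposite sense of induction. Fallback, resolution in place of catalysis: from 2 and 3 the uncatalysed allylboration (toluene, rt) should give the racemic lactone F1 with the same relative configuration. Opening with (S)-1-phenylethylamine and AlMe3 gives the diastereomeric hydroxy amides, the (4S,5R)-amide F2 and the (4R,5S)-amide F3, which are separated. F2 is relactonised with p-TsOH in hot toluene and comes back to the route at 5.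

Step 8. What may go wrong: slow ligand exchange at the neopentyl-type vinyl group, or failure of the lactone carbonyl to insert through the strained bridged titanacycle, so that reduction of the lactone takes over. Fallback, ring closure on an open-chain ester through a chair: from 13, KOH in aqueous MeOH then MeI in DMF gives the hydroxy methyl ester F4, which is silylated at once with Me3Si-imidazole to the trimethylsilyl ether F5. Kulinkovich cyclisation of F5 under the titanium conditions of step 8 gives the silylated cyclopropanol F6, and K2CO3 in MeOH removes the trimethylsilyl group to rejoin the route at 14.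

Step 10. What may go wrong: poor facial selectivity in the protonation at C1, or an equilibrium that does not favour the arm-equatorial epimer enough. Fallback, separation and recycling in place of selective protonation: from 16, hydrolysis gives 17 together with its C1 epimer F7. The two are separated by chromatography, F7 is re-equilibrated with DBU in CH2Cl2 and resubmitted, and the material returns to the route at 17.

Step 14. What may go wrong: methyl delivery from the C1 side after a ring flip, or gamma-protonation of the carbanion to a vinyl sulfone. Fallback, a different geometry-setting event: from 20, CH2=C(CH3)MgBr with CeCl3 gives the tertiary allylic alcohol F8. Oxidative 1,3-transposition of the Babler–Dauben type with an oxoammonium salt gives 26 together with the (E)-enal F9; these are separated, F9 is recycled by sensitised photoisomerisation, and the route is rejoined at 26.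

Step 15. What may go wrong: attack of unreacted carbanion on the aldehyde as it forms, or oxygenation at the gamma-carbon. Fallback, an electrophilic sequence with no carbanion: from 20, HC≡CMgBr with CeCl3 and then Ac2O gives the propargylic acetate F10. AgSbF6-catalysed [3,3] shift (Saucy–Marbet rearrangement) gives the allenyl acetate F11. After removal of silver, N-iodosuccinimide in wet acetone should attack the central allene carbon from the C3 side to give the alpha-iodo enal F12. Stille coupling with Me4Sn (Pd2(dba)3, AsPh3, CuI) returns to the route at 26.

## Further compounds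

F1 | step 2 | racemic lactone (5 and its enantiomer) | O=C1CC[C@](C)(O1)[C@@](C)(C=C)CCC=C(C)C.O=C1CC[C@@](C)(O1)[C@](C)(C=C)CCC=C(C)C
F2 | step 2 | (4S,5R)-5-ethenyl-4-hydroxy-4,5,9-trimethyl-N-[(1S)-1-phenylethyl]dec-8-enamide | C[C@H](NC(=O)CC[C@](C)(O)[C@@](C)(C=C)CCC=C(C)C)c1ccccc1
F3 | step 2 | (4R,5S)-5-ethenyl-4-hydroxy-4,5,9-trimethyl-N-[(1S)-1-phenylethyl]dec-8-enamide | C[C@H](NC(=O)CC[C@@](C)(O)[C@](C)(C=C)CCC=C(C)C)c1ccccc1
F4 | step 8 | hydroxy methyl ester from opening of 13 | COC(=O)CC[C@](C)(O)[C@@](C)(C=C)CC/C=C(\C)[C@H](O[Si](C)(C)C(C)(C)C)C/C=C(\C)CCC=C(C)C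
F5 | step 8 | trimethylsilyl ether of F4 | COC(=O)CC[C@](C)(O[Si](C)(C)C)[C@@](C)(C=C)CC/C=C(\C)[C@H](O[Si](C)(C)C(C)(C)C)C/C=C(\C)CCC=C(C)C
F6 | step 8 | cyclopropanol 14 with the C5 oxygen as trimethylsilyl ether | O[C@@]12CC[C@](C)(O[Si](C)(C)C)[C@](C)(CC/C=C(\C)[C@H](O[Si](C)(C)C(C)(C)C)C/C=C(\C)CCC=C(C)C)[C@@H]1C2
F7 | step 10 | C1 epimer of 17 (allyl trans to both methyls) | C=CC[C@@H]1C(=O)CC[C@](C)(O)[C@]1(C)CC/C=C(\C)[C@H](O[Si](C)(C)C(C)(C)C)C/C=C(\C)CCC=C(C)C
F8 | step 14 | C2 prop-1-en-2-yl carbinol from 20 (hydroxyl axial, cis to the methyls) | CC[Si](CC)(CC)OCCC[C@H]1[C@](O)(C(C)=C)CC[C@](C)(O[Si](CC)(CC)CC)[C@]1(C)CC/C=C(\C)[C@H](O[Si](C)(C)C(C)(C)C)C/C=C(\C)CCC=C(C)C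
F9 | step 14 | (E)-enal isomer of 26 (formyl trans to C1) | CC[Si](CC)(CC)OCCC[C@H]1/C(=C(\C)C=O)CC[C@](C)(O[Si](CC)(CC)CC)[C@]1(C)CC/C=C(\C)[C@H](O[Si](C)(C)C(C)(C)C)C/C=C(\C)CCC=C(C)C
F10 | step 15 | propargylic acetate of the C2 ethynyl carbinol | CC[Si](CC)(CC)OCCC[C@H]1[C@](OC(C)=O)(C#C)CC[C@](C)(O[Si](CC)(CC)CC)[C@]1(C)CC/C=C(\C)[C@H](O[Si](C)(C)C(C)(C)C)C/C=C(\C)CCC=C(C)C
F11 | step 15 | allenyl acetate (C2=C=CH–OAc, both allene axial epimers) | CC[Si](CC)(CC)OCCC[C@H]1C(=C=COC(C)=O)CC[C@](C)(O[Si](CC)(CC)CC)[C@]1(C)CC/C=C(\C)[C@H](O[Si](C)(C)C(C)(C)C)C/C=C(\C)CCC=C(C)C
F12 | step 15 | alpha-iodo enal (iodine cis to C3, formyl cis to C1) | CC[Si](CC)(CC)OCCC[C@H]1/C(=C(/I)C=O)CC[C@](C)(O[Si](CC)(CC)CC)[C@]1(C)CC/C=C(\C)[C@H](O[Si](C)(C)C(C)(C)C)C/C=C(\C)CCC=C(C)C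
A1 | alternative 1 | 1-alkyl-2-silyloxy diene, (Z)-enol ether with the alkyl group trans to the vinyl group | C=C/C(O[Si](C)(C)C(C)(C)C)=C/CCCO[Si](C)(C)C(C)(C)C
A2 | alternative 1 | 5-menthyloxy-3,4-dimethylfuran-2(5H)-one | CC1=C(C)[C@H](O[C@@H]2C[C@H](C)CC[C@H]2C(C)C)OC1=O
A3 | alternative 1 | cis-fused bicyclic lactone acetal with the ring silyl enol ether | CC(C)(C)[Si](C)(C)OCCC[C@H]1C(O[Si](C)(C)C(C)(C)C)=CC[C@]2(C)C(=O)O[C@@H](O[C@@H]3C[C@H](C)CC[C@H]3C(C)C)[C@]12C
A4 | alternative 2 | 1,7-enyne with the C5 trimethylsilyl ether | CC#CCC[C@](C)(O[Si](C)(C)C)[C@@](C)(C=C)CCC=C(C)C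
A5 | alternative 2 | cyclohexane diiodide with iodomethyl on C1 and the (Z)-alkenyl iodide | IC[C@H]1/C(=C(/C)I)CC[C@](C)(O[Si](C)(C)C)[C@]1(C)CCC=C(C)C
A6 | alternative 3 | bromoacetal of (4S)-4-hydroxy-3,4-dimethylcyclohex-2-enone | O=C1C=C(C)[C@@](C)(OC(CBr)OCC)CC1
A7 | alternative 3 | allyltributylstannane | C=CC[Sn](CCCC)(CCCC)CCCC
A8 | alternative 3 | cis-fused bicyclic acetal ketone with the C1 allyl group | C=CC[C@H]1C(=O)CC[C@]2(C)OC(OCC)C[C@]12C
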